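**Assumption:** (S)-Trolox (≥98% ee) and (E,E)-farnesyl bromide are taken as catalogue items. If only racemic Trolox is available, it is resolved classically as an α-methylbenzylamine salt.

## Retrosynthetic overview
1. Target 9 comes from O-desilylation of 8, and 8 comes from reductive removal of an allylic sulfone from 7.
2. The key disconnection is C1'–C2': chromanylmethyl triflate 4 (electrophile) plus lithiated (E,E)-farnesyl phenyl sulfone 6, a C15 nucleophile that already carries both E-olefins.
3. Triflate 4 comes from (S)-Trolox 1 by silylation, reduction and triflation. The C2 stereocentre is bought: the (S)-acid has the same spatial arrangement as the (2R)-tocotrienol, and only the CIP ranking changes.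
4. Sulfone 6 comes from (E,E)-farnesyl bromide 5 and PhSO2Na.
5. No ring is formed. The arene and the dihydropyran ring both arrive intact in 1.

## Route

**Step 1**
Reactants: 1, (S)-Trolox [(2S)-6-hydroxy-2,5,7,8-tetramethylchroman-2-carboxylic acid]
Product: 2, TBS (2S)-6-(TBSO)-2,5,7,8-tetramethylchroman-2-carboxylate (silyl ether and silyl ester)
Conditions: TBSCl (3 equiv), imidazole (6 equiv), DMF, rt → 50 °C; quick hexane/water work-up, used crude
Reagents that add atoms: TBSCl, CC(C)(C)[Si](C)(C)Cl
Why: Imidazole-promoted exhaustive silylation (Corey TBS protection) masks the acidic, oxidation-prone phenol and also caps the acid, while the quaternary C2 centre is not touched.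

**Step 2**
Reactants: 2
Product: 3, [(2S)-6-(TBSO)-2,5,7,8-tetramethylchroman-2-yl]methanol
Conditions: LiAlH4 (3 equiv), THF, 0 °C → rt; Rochelle salt work-up
Reagents that add atoms: none
Why: Hydride reduction converts the silyl ester, and any acid formed by adventitious hydrolysis, into the same primary alcohol, while the di-ortho-methyl-shielded aryl TBS ether and C2 are unaffected.

**Step 3**
Reactants: 3
Product: 4, [(2S)-6-(TBSO)-2,5,7,8-tetramethylchroman-2-yl]methyl trifluoromethanesulfonate
Conditions: Tf2O (1.2 equiv), pyridine, CH2Cl2, −78 → 0 °C; short silica plug, used immediately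
Reagents that add atoms: triflic anhydride, O=S(=O)(OS(=O)(=O)C(F)(F)F)C(F)(F)F
Why: O-sulfonylation installs a leaving group reactive enough for a neopentyl-type carbon, and E2 is impossible because the adjacent carbon is quaternary.

**Step 4**
Reactants: 5, (2E,6E)-farnesyl bromide
Product: 6, (2E,6E)-farnesyl phenyl sulfone
Conditions: PhSO2Na (1.3 equiv), DMF, 0 °C → rt
Reagents that add atoms: sodium benzenesulfinate, [Na+].[O-]S(=O)c1ccccc1
Why: SN2 S-alkylation of the sulfinate at the primary allylic bromide gives the sulfone with both E-olefins preserved.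

**Step 5**
Reactants: 4 and 6 (1.3 equiv)
Product: 7, (2S)-6-(TBSO)-2,5,7,8-tetramethyl-2-[(3E,7E)-2-(phenylsulfonyl)-4,8,12-trimethyltrideca-3,7,11-trienyl]chroman, about 1:1 epimers at C2'
Conditions: 6, n-BuLi (1.25 equiv), THF/HMPA (4:1), −78 °C; then 4, −78 °C → rt
Reagents that add atoms: none
Why: α-Selective alkylation of the sulfonyl-stabilised allyl anion (Julia/Biellmann-type SN2 coupling) occurs at CH2 and not at C2, so C2 keeps its geometry (labelled S here only because of CIP ranking), and the new C2' centre is irrelevant because Step 6 destroys it.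

**Step 6**
Reactants: 7
Product: 8, (2R,3'E,7'E)-α-tocotrienol TBS ether
Conditions: PdCl2(dppp) (5–10 mol %), LiEt3BH (3 equiv), THF, 0 °C → rt
Reagents that add atoms: none
Why: In this Pd-catalysed reductive desulfonylation (Tsuji–Trost-type ionisation, Inomata–Kotake conditions), hydride is delivered to the less substituted, sulfone-bearing terminus of the syn-π-allyl complex, so the Δ3' olefin stays in place and stays E, while the isolated trisubstituted olefins and the aryl TBS ether are inert.

**Step 7**
Reactants: 8
Product: 9, (2R)-2,5,7,8-tetramethyl-2-[(3E,7E)-4,8,12-trimethyltrideca-3,7,11-trienyl]chroman-6-ol, (R)-α-tocotrienol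
Conditions: TBAF (1.2 equiv), THF, 0 °C, Ar; aq NH4Cl quench
Reagents that add atoms: none
Why: Fluoride-driven desilylation frees the phenol without acid, so there is no polyene cyclisation or chroman opening, and it leaves the olefin geometry and C2 unchanged.

## Compound list
1 | (S)-Trolox | OC(=O)[C@]1(C)CCc2c(C)c(O)c(C)c(C)c2O1 | starting material
2 | bis-TBS (S)-Trolox (silyl ether/silyl ester) | CC(C)(C)[Si](C)(C)OC(=O)[C@]1(C)CCc2c(C)c(O[Si](C)(C)C(C)(C)C)c(C)c(C)c2O1 | intermediate
3 | (S)-6-OTBS-chroman-2-methanol | OC[C@]1(C)CCc2c(C)c(O[Si](C)(C)C(C)(C)C)c(C)c(C)c2O1 | intermediate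
4 | (S)-6-OTBS-chroman-2-ylmethyl triflate | FC(F)(F)S(=O)(=O)OC[C@]1(C)CCc2c(C)c(O[Si](C)(C)C(C)(C)C)c(C)c(C)c2O1 | intermediate
5 | (2E,6E)-farnesyl bromide | CC(C)=CCC/C(C)=C/CC/C(C)=C/CBr | starting material
6 | (2E,6E)-farnesyl phenyl sulfone | CC(C)=CCC/C(C)=C/CC/C(C)=C/CS(=O)(=O)c1ccccc1 | intermediate
7 | 2'-phenylsulfonyl α-tocotrienol TBS ether (C2 fixed, C2' epimers) | CC(C)=CCC/C(C)=C/CC/C(C)=C/C(C[C@]1(C)CCc2c(C)c(O[Si](C)(C)C(C)(C)C)c(C)c(C)c2O1)S(=O)(=O)c1ccccc1 | intermediate
8 | (R)-α-tocotrienol TBS ether | CC(C)=CCC/C(C)=C/CC/C(C)=C/CC[C@]1(C)CCc2c(C)c(O[Si](C)(C)C(C)(C)C)c(C)c(C)c2O1 | intermediate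
9 | (R)-α-tocotrienol (CID 5282347) | CC(C)=CCC/C(C)=C/CC/C(C)=C/CC[C@]1(C)CCc2c(C)c(O)c(C)c(C)c2O1 | target

## Summary
Total steps: 7. Longest linear sequence: 6 (1→2→3→4→7→8→9).

**Steps most likely to fail**
1. **Step 5** (SN2 of a bulky carbanion at a neopentyl-type triflate).
   - Fallback: use a small nucleophile and build the chain in two pieces.
   - Treat 4 with allylMgBr/CuI, then cleave the only alkene present (OsO4/NaIO4) to the C3' aldehyde.
   - Run an E-selective HWE with triethyl 2-phosphonopropionate, reduce with DIBAL, and convert to the allylic bromide.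
   - Alkylate lithiated geranyl phenyl sulfone at this unhindered allylic carbon, then finish with Steps 6 and 7.
2. **Step 6** (olefin migration or E/Z erosion during desulfonylation).
   - Fallback: a sulfur-free sp3–sp2 disconnection at C2'–C3'.
   - Oxidise 3 by Swern, methylenate by Wittig to the 2-vinylchroman, and hydroborate with 9-BBN.
   - Carry out a B-alkyl Suzuki–Miyaura coupling with (1E,5E)-1-iodo-2,6,10-trimethylundeca-1,5,9-triene, made by Negishi Zr-catalysed carboalumination/iodination of (E)-6,10-dimethylundeca-5,9-dien-1-yne.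
   - No allyl-metal intermediate is ever formed on this path.
3. **Step 1** (incomplete silylation of the hindered phenol, labile silyl ester).
   - Fallback: separate the two functions. Fischer esterification (MeOH, H+) gives the stable, purifiable methyl ester.
   - TBSOTf/2,6-lutidine then silylates the phenol alone, and LiAlH4 gives 3. This costs one extra step.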